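Compound numbers used throughout (SMILES in the list after the steps): 1 propargyl bromide, 2 ethynylmagnesium bromide, 3 penta-1,4-diyne, 4 its 1,5-dilithio derivative, 5 the bis-ynolate, 6 the bis(siloxyalkyne), 7 chloroacetaldehyde dimethyl acetal, 8 sodium methoxyethynide, 9 methoxyacetylene, 10 propionyl chloride, 11 methylketene, 12 the cyclobutenone, 13 the vinylketene, 14 and 15 first cyclobutenone adduct and dienylketene, 16 the mono-annulated phenol, 17 and 18 second adduct and dienylketene, 19 the bis(silyl ether) diarylmethane, 20 the tetraphenol, 21 the target.

## Analysis of the target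

Target 21 consists of two identical benzene rings (ring A and ring B) joined through one CH2 group at C3' and C3'''. Every ring carbon is substituted and there is no stereocentre, so the problem is purely one of regiochemistry. Going round each ring: C1' isovaleryl, C2' OH, C3' bridge, C4' OH, C5' methyl, C6' OMe; the three oxygens are mutually meta (a phloroglucinol pattern) and only the one at C6' is methylated. The free phenols are easily oxidised under base, and the C6' methyl ether lies ortho to the ketone, where strong Lewis acids such as AlCl3 can cleave it. The bridge joins two carbons that are each flanked by two hydroxyls and para to a methoxy group, so ipso-protonation and retro-Friedel–Crafts loss of the benzyl unit are possible in strong acid while the rings are not yet acylated. The difficulty is that in a phloroglucinol precursor the three oxygens and the three carbons between them are nearly equivalent, so electrophilic substitution and O-alkylation give little control over which oxygen is methylated and where methyl, bridge and acyl group go. The strategy rests on reading C2'–C3'–CH2–C3'''–C2''' as a penta-1,4-diyne oxygenated at both ends: C3' and C3''' are the inner alkyne carbons, C2' and C2''' the oxygen-bearing ones, and the bridge is the propargylic CH2. The other four carbons of each ring (C4', C5', C6', C1' with OH, CH3, OCH3 and H) then map onto an alkoxy-substituted vinylketene, so one thermal cascade can close ring A and ring B with all three oxygens already differentiated.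

## Retrosynthetic reasoning

The two aryl–acyl bonds C1'–C(=O) of 21 are cut first, leading back to tetraphenol 20. In 20, C1' is the only ring carbon that still bears hydrogen, and it is activated by an ortho hydroxyl, an ortho methoxy and a para hydroxyl group, so a twofold C-acylation has no regiochemical choice to make. Carrying the acyl groups through the ring synthesis instead would require an acylated four-carbon partner whose ketene chemistry is hard to predict. The forward reaction must acylate carbon twice while leaving the bridge and the C6' ether intact.

The two O–H bonds at C2' and C2''' of 20 are traced back to O–Si bonds in 19. This costs one deprotection, but the silyl groups are not chosen as protecting groups: they are what remains of the activating group on the alkyne, and they mark the C2' oxygen as different from the C4' hydroxyl and the C6' methoxy group.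

In 19 each ring is cut at C3'–C4' and C1'–C2', with C4'–C5' regarded as the bond closed last. This releases the whole C2'–C3'–CH2–C3'''–C2''' chain as bis(siloxyalkyne) 6 and each remaining four-carbon unit as vinylketene 13, which is stored as cyclobutenone 12. Other cuts through the rings would either separate the bridge from the rings, so that a ring-joining step with its own regiochemistry would be needed, or would not place the three oxygens in different building blocks. Here the C4' oxygen is the ketene carbonyl, the C6' oxygen is the enol ether of 12 and the C2' oxygen comes from 6, so the OH/OMe/OSi pattern follows from which atom comes from which partner. The forward reaction has to open 12 to 13, join it to each alkyne of 6 with the ketene carbon on the oxygen-remote alkyne carbon (14, then 15), close and aromatise the first ring (16) and repeat this once (17, 18), without disturbing the doubly propargylic CH2.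

Diyne 6 is cut at its two C(sp)–O bonds, leading through bis-ynolate 5 and dilithio compound 4 to hydrocarbon 3. The oxygen is brought in as an electrophile onto an acetylide carbon and the silyl group is then placed on the ynolate oxygen. An ester-homologation route is avoided because it would have to pass through a malonate-type CH2 that is too acidic. Hydrocarbon 3 is cut at one C(sp3)–C(sp) bond into propargyl bromide 1 and ethynylmagnesium bromide 2; the forward reaction is a copper-catalysed coupling.

Cyclobutenone 12 is cut in a retro-[2+2] sense at C1–C2 and C3–C4 into methylketene 11 and methoxyacetylene 9. The polarity of both partners puts the methoxy group at C3 and the methyl group at C4, which is the arrangement that later places OMe at C6' and CH3 at C5'. Ketene 11 is made in the flask from propionyl chloride 10, and 9 comes by double elimination, through its sodium salt 8, from chloroacetal 7.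

## Alternatives that were turned down

Alternative 1: Here the two O–CH3 bonds at C6' and C6''' are the last bonds made, and the carbon skeleton is the hexaphenol dimer bis[2,4,6-trihydroxy-3-methyl-5-(3-methylbutanoyl)phenyl]methane A3, available by classical acylation and methylene coupling of a C-methylphloroglucinol.
- **Forward key step:** The four hydroxyls that flank the bridge are tied pairwise across the two rings by two di-tert-butylsilylene units to give the doubly bridged hexaphenol A2. Its only free hydroxyls are at C6' and C6''', and MeI with Ag2O methylates them to the doubly silylene-bridged target A1; fluoride then releases 21.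
- **For it:** It is short and starts from cheap aromatic material. The acyl groups are in place early, so the bridge is never exposed to acid on an unacylated ring. Any inter-ring pairing of the four bridge-flanking oxygens leaves the same two hydroxyls free.
- **Against it:** Closing two eight-membered dioxasilocine rings on one diarylmethane competes with intermolecular silylene bridging and with partial silylation. The hydroxyl to be methylated is hydrogen-bonded to the ketone and flanked by acyl and methyl groups, so it is a poor nucleophile. Aryl silyl ethers ortho to a carbonyl group are labile and may migrate or be lost under Ag2O/MeI. A3 is prone to oxidation and to bridge scrambling in base.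
- **Comparison:** Alternative 1 is stronger in step count and in cost of materials. The chosen route offers in return an oxygen pattern that is fixed by bond construction, with no selective protection or selective alkylation to be got right on a hexaphenol.

Alternative 2: Each ring is cut at C1'–acyl and C6'–O, which makes C1'–C6' an aryne bond.
- **Forward key step:** CsF acts on the methylene-bridged bis(ortho-silylaryl triflate) A5, bis[2,6-bis(methoxymethoxy)-3-methyl-4-(trifluoromethanesulfonyloxy)-5-(trimethylsilyl)phenyl]methane, and generates an aryne in each ring. Isovalerate adds with its oxygen at C6', the carbon remote from the inductively withdrawing C2' alkoxy group, and the aryl anion at C1' takes over the acyl group. The product is bis[4-hydroxy-2,6-bis(methoxymethoxy)-3-methyl-5-(3-methylbutanoyl)phenyl]methane A4, which would be O-methylated and freed of its methoxymethyl groups.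
- **For it:** Acyl group and C6' oxygen arrive together with predictable regiochemistry, and the C6' hydroxyl emerges as the only free phenol, so its methylation is unambiguous. On one point it is stronger than the chosen route: it needs no late Friedel–Crafts acylation in acid on the bridged dimer.
- **Against it:** A5 is a hexasubstituted arene twice over, and installing an ortho silyl/triflate pair on a ring that is already pentasubstituted, together with the bridge, needs a linear sequence longer than the entire chosen route. Each aryne is flanked on both sides, the second is generated beside a phenoxide and a ketone, and simple protonation to the aryl ester without acyl transfer competes; any inefficiency counts twice.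
- **Comparison:** The chosen route reaches both of its key-step partners in two steps each and makes the rings rather than decorating them.

Alternative 3: The two C2'–O bonds are cut, so the precursor is the resorcinol-level dimer bis[4-methoxy-3-methyl-5-(3-methylbutanoyl)-2-(pivaloyloxy)phenyl]methane A7, which has a single C–H per ring, at C2'.
- **Forward key step:** Pd(OAc)2 (divalent palladium) with PhI(OCOCF3)2 in trifluoroacetic acid and its anhydride should effect ketone-directed cyclopalladation, oxidation to tetravalent palladium and C–O reductive elimination. After hydrolysis of the trifluoroacetate this gives bis[6-hydroxy-4-methoxy-3-methyl-5-(3-methylbutanoyl)-2-(pivaloyloxy)phenyl]methane A6, and removal of the pivalates gives 21.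
- **For it:** The step is catalytic, the site is unambiguous because it is the only C–H, and the precursor has one oxygen fewer per ring. In catalytic economy and in avoiding sensitive alkynes it is stronger than the chosen route.
- **Against it:** The C–H to be palladated lies between the acyl-bearing C1' and the bridge-bearing C3', and cyclometalation at a position with two ortho neighbours is strongly disfavoured. The doubly benzylic CH2 and the electron-rich rings are exposed to a trivalent iodine oxidant in strong acid, which invites benzylic oxidation, oxidative dearomatisation and bridge cleavage. A7 itself still needs regiocontrolled arene chemistry.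
- **Comparison:** The chosen route uses no oxidant on the electron-rich dimer and builds the oxygen pattern directly.

Key step: step 5

Remark on the chemistry: methoxyacetylene 9 is treated as a reagent that is not reliably purchasable and is therefore prepared (step 3); cyclobutenone 12 is used as the racemate because its stereocentre is destroyed when the ring opens.

## Route

Step 1
Reactants: 1 propargyl bromide; 2 ethynylmagnesium bromide
Product: 3 penta-1,4-diyne
Conditions: CuBr (3 mol %), THF, 20 → 50 °C; aq NH4Cl; co-distilled with THF, dried and used as an assayed solution
Reagents that add atoms: none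
Why: Copper-catalysed SN2 coupling of an alkynyl Grignard reagent with a propargylic bromide is the standard construction of a skipped diyne; the medium is not basic enough to isomerise the product to the conjugated diyne. The volatile product is not concentrated but carried on in THF.

Step 2
Reactants: 3 penta-1,4-diyne
Product: 6 1,5-bis(triisopropylsilyloxy)penta-1,4-diyne, via 1,5-dilithiopenta-1,4-diyne 4 (not isolated), via dilithium penta-1,4-diyne-1,5-diolate 5 (not isolated)
Conditions: LiN(SiMe3)2 (2.1 equiv), THF, −78 °C; LiOOt-Bu (2.2 equiv, from t-BuOOH and LiN(SiMe3)2), −78 → 0 °C; TIPSOTf (2.3 equiv), −78 → 0 °C; pentane/aq NaHCO3, Et3N-deactivated silica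
Reagents that add atoms: tert-butyl hydroperoxide, CC(C)(C)OO; triisopropylsilyl trifluoromethanesulfonate (TIPSOTf), CC(C)[Si](OS(=O)(=O)C(F)(F)F)(C(C)C)C(C)C
Why: The terminal C–H bonds are the most acidic sites of 3 and are removed at −78 °C to give 4; LiOOt-Bu then acts as an oxenoid that transfers oxygen to each acetylide carbon with loss of LiOt-Bu (the known acetylide-to-ynolate oxidation) to give 5. The bulky silyl triflate reacts at the ynolate oxygen and not at carbon, giving the bis(siloxyalkyne).

Step 3
Reactants: 7 2-chloro-1,1-dimethoxyethane (chloroacetaldehyde dimethyl acetal)
Product: 9 methoxyacetylene, via sodium methoxyethynide 8 (not isolated)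
Conditions: NaNH2 (3.1 equiv), liquid NH3, −33 °C; cold saturated aq NaCl, −70 °C; distilled into a cold trap
Reagents that add atoms: none
Why: Twofold base-induced elimination (methanol, then HCl) with NaNH2 in liquid ammonia is the classical preparation of alkoxyacetylenes; the third equivalent of base holds the product as acetylide 8 until the cold aqueous quench, after which the low-boiling ynol ether is distilled off.

Step 4
Reactants: 9 methoxyacetylene; 10 propionyl chloride
Product: 12 racemic 3-methoxy-4-methylcyclobut-2-en-1-one, via methylketene 11 (not isolated)
Conditions: 10 added slowly to 9 (2 equiv) and Et3N (1.2 equiv), CH2Cl2, 0 → 20 °C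
Reagents that add atoms: none
Why: Dehydrochlorination of 10 gives 11, which is trapped by the excess ynol ether in the known ketene–alkoxyacetylene [2+2] cycloaddition; the ketene carbonyl carbon bonds to the terminal carbon of 9 and the methyl-bearing carbon to the methoxy-bearing one, giving the 3-methoxy-4-methyl pattern. The C4 stereocentre forms without control (racemate), which is immaterial because it is lost in step 5.

Step 5
Reactants: 6 1,5-bis(triisopropylsilyloxy)penta-1,4-diyne; 12 racemic 3-methoxy-4-methylcyclobut-2-en-1-one (2.4 equiv)
Product: 19 bis[2-hydroxy-4-methoxy-3-methyl-6-(triisopropylsilyloxy)phenyl]methane, via vinylketene 13 (not isolated), via first cyclobutenone adduct 14 (not isolated), via first dienylketene 15 (not isolated), via mono-annulated phenol 16 (not isolated), via second cyclobutenone adduct 17 (not isolated), via second dienylketene 18 (not isolated)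
Conditions: toluene (0.1 M, degassed), sealed tube, 80 °C, then 110 °C to complete
Reagents that add atoms: none
Why: On heating, 12 opens by conrotatory 4π electrocyclic cleavage of its C1–C4 bond to vinylketene 13, with the methyl group turning outward (so no 1,5-hydrogen shift to the ketene is possible) and with loss of the stereocentre. The electrophilic ketene carbon of 13 bonds to the oxygen-remote carbon of one siloxyalkyne of 6 and the ketene α-carbon to the silyloxy carbon, a regiospecific [2+2] cycloaddition that gives 14 and creates C3'–C4' and C1'–C2'. Reversible 4π opening of 14 gives dienylketene 15, whose isomer with the alkenyl group turned inward closes by thermal disrotatory 6π electrocyclisation (C4'–C5'); tautomerisation of the resulting cyclohexadienone then makes the first benzene ring of 16 irreversibly. The second siloxyalkyne of 16 repeats the sequence through 17 and 18, so both rings are closed in the same pericyclic mode and the bridge carbon is never touched. The closest known reaction type is the Danheiser benzannulation of cyclobutenones with triisopropylsiloxyalkynes to resorcinol monosilyl ethers; its use twice on one skipped diyne and with a 3-alkoxy-substituted cyclobutenone is untested. No stereocentre is formed. The selectivity needed is regiochemical: the polarisation of the siloxyalkyne fixes OH at C4' and OSi at C2' on either side of C3', and the substitution of 12 fixes CH3 at C5', OCH3 at C6' and H at C1'; the neutral conditions keep the doubly propargylic CH2 from isomerising.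

Step 6
Reactants: 19 bis[2-hydroxy-4-methoxy-3-methyl-6-(triisopropylsilyloxy)phenyl]methane
Product: 20 bis(2,6-dihydroxy-4-methoxy-3-methylphenyl)methane
Conditions: Bu4NF (2.4 equiv), AcOH (2.4 equiv), THF, 0 °C, argon
Reagents that add atoms: none
Why: Fluoride cleaves the two aryl O–Si bonds, driven by the strong Si–F bond; acetic acid protonates the phenoxides as they form, so the electron-rich tetraphenol is not left as an easily oxidised anion.

Step 7
Reactants: 20 bis(2,6-dihydroxy-4-methoxy-3-methylphenyl)methane
Product: 21 3',3'''-methylenebis(2',4'-dihydroxy-6'-methoxy-beta,5'-dimethylbutyrophenone) (target)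
Conditions: isovaleric acid (3 equiv), BF3·OEt2 (as solvent), 60 °C, argon; aq NaOAc
Reagents that add atoms: isovaleric acid (3-methylbutanoic acid), CC(C)CC(=O)O
Why: BF3-promoted Friedel–Crafts C-acylation of a phenol with a carboxylic acid (directly or by O-acylation and Fries shift) is a standard route to ortho-hydroxyaryl ketones; C1' is the only unsubstituted carbon of each ring and is activated by two ortho and one para oxygen. Each acylated ring is deactivated toward ipso attack at C3', and BF3, unlike AlCl3, should leave the C6' methyl ether intact.

## Compound list

1 | propargyl bromide (3-bromoprop-1-yne) | C#CCBr | starting material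
2 | ethynylmagnesium bromide | C#C[Mg]Br | starting material
3 | penta-1,4-diyne | C#CCC#C | intermediate
4 | 1,5-dilithiopenta-1,4-diyne | [Li]C#CCC#C[Li] | intermediate
5 | dilithium penta-1,4-diyne-1,5-diolate | [Li]OC#CCC#CO[Li] | intermediate
6 | 1,5-bis(triisopropylsilyloxy)penta-1,4-diyne | CC(C)[Si](OC#CCC#CO[Si](C(C)C)(C(C)C)C(C)C)(C(C)C)C(C)C | intermediate
7 | 2-chloro-1,1-dimethoxyethane | COC(CCl)OC | starting material
8 | sodium methoxyethynide | COC#C[Na] | intermediate
9 | methoxyacetylene (methoxyethyne) | COC#C | intermediate
10 | propionyl chloride | CCC(=O)Cl | starting material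
11 | methylketene (prop-1-en-1-one) | CC=C=O | intermediate
12 | racemic 3-methoxy-4-methylcyclobut-2-en-1-one | COC1=CC(=O)C1C | intermediate
13 | (3Z)-3-methoxypenta-1,3-dien-1-one | C/C=C(\OC)C=C=O | intermediate
14 | racemic 4-[(1Z)-1-methoxyprop-1-en-1-yl]-3-(triisopropylsilyloxy)-2-[3-(triisopropylsilyloxy)prop-2-yn-1-yl]cyclobut-2-en-1-one | O=C1C(CC#CO[Si](C(C)C)(C(C)C)C(C)C)=C(O[Si](C(C)C)(C(C)C)C(C)C)C1/C(OC)=C/C | intermediate
15 | (3E,5Z)-5-methoxy-3-(triisopropylsilyloxy)-2-[3-(triisopropylsilyloxy)prop-2-yn-1-yl]hepta-1,3,5-trien-1-one | O=C=C(CC#CO[Si](C(C)C)(C(C)C)C(C)C)/C(O[Si](C(C)C)(C(C)C)C(C)C)=C\C(OC)=C\C | intermediate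
16 | 3-methoxy-2-methyl-5-(triisopropylsilyloxy)-6-[3-(triisopropylsilyloxy)prop-2-yn-1-yl]phenol | COc1cc(O[Si](C(C)C)(C(C)C)C(C)C)c(CC#CO[Si](C(C)C)(C(C)C)C(C)C)c(O)c1C | intermediate
17 | racemic 2-{[2-hydroxy-4-methoxy-3-methyl-6-(triisopropylsilyloxy)phenyl]methyl}-4-[(1Z)-1-methoxyprop-1-en-1-yl]-3-(triisopropylsilyloxy)cyclobut-2-en-1-one | O=C1C(Cc2c(O)c(C)c(OC)cc2O[Si](C(C)C)(C(C)C)C(C)C)=C(O[Si](C(C)C)(C(C)C)C(C)C)C1/C(OC)=C/C | intermediate
18 | (3E,5Z)-2-{[2-hydroxy-4-methoxy-3-methyl-6-(triisopropylsilyloxy)phenyl]methyl}-5-methoxy-3-(triisopropylsilyloxy)hepta-1,3,5-trien-1-one | O=C=C(Cc1c(O)c(C)c(OC)cc1O[Si](C(C)C)(C(C)C)C(C)C)/C(O[Si](C(C)C)(C(C)C)C(C)C)=C\C(OC)=C\C | intermediate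
19 | bis[2-hydroxy-4-methoxy-3-methyl-6-(triisopropylsilyloxy)phenyl]methane | COc1cc(O[Si](C(C)C)(C(C)C)C(C)C)c(Cc2c(O)c(C)c(OC)cc2O[Si](C(C)C)(C(C)C)C(C)C)c(O)c1C | intermediate
20 | bis(2,6-dihydroxy-4-methoxy-3-methylphenyl)methane | COc1cc(O)c(Cc2c(O)cc(OC)c(C)c2O)c(O)c1C | intermediate
21 | 3',3'''-methylenebis(2',4'-dihydroxy-6'-methoxy-beta,5'-dimethylbutyrophenone) | COc1c(C)c(O)c(Cc2c(O)c(C)c(OC)c(C(=O)CC(C)C)c2O)c(O)c1C(=O)CC(C)C | target

## Step count and risk

Total step count: 7. Longest linear sequence: 5 steps (1, 2, 5, 6, 7; the branch 3, 4, 5, 6, 7 is equally long).

Steps least certain to work: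

**Step 5 (key step).** The alkoxy-stabilised cyclobutenone 12 should open more slowly than the alkyl- or aryl-substituted cyclobutenones normally used, so the second annulation is the likely point of failure. While it waits, the phenol of the ring formed first can trap ketene intermediates as esters or, within 18, as a lactone, and can add to the neighbouring siloxyalkyne of 16. The remaining siloxyalkyne can also be lost by thermal silyl shift to a silylketene. Fallback: the rings are closed one at a time with the phenol capped in between, setting out from 6 and returning at 20.
- Diyne 6, in twofold excess, is heated with one equivalent of 12 and the reaction is stopped at the mono-annulated phenol 16, which is isolated.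
- The phenol of 16 is silylated at once (TBSCl, imidazole, DMF) to tert-butyl{3-methoxy-2-methyl-5-(triisopropylsilyloxy)-6-[3-(triisopropylsilyloxy)prop-2-yn-1-yl]phenoxy}dimethylsilane F1.
- F1, which has no free hydroxyl next to its alkyne, is heated with 12 to give 2-{[2-(tert-butyldimethylsilyloxy)-4-methoxy-3-methyl-6-(triisopropylsilyloxy)phenyl]methyl}-5-methoxy-6-methyl-3-(triisopropylsilyloxy)phenol F2 by the same cascade.
- Buffered Bu4NF removes all three silyl groups and gives 20.

**Step 2.** Base-induced prototropic isomerisation of the skipped diyne during metalation is possible. More likely is incomplete oxidation of the second terminus of the aggregated, poorly soluble dilithio species, which would leave mono- and bis-oxidised material that is hard to separate because siloxyalkynes tolerate little chromatography. Fallback: the two oxygens are introduced one after the other through monoanionic intermediates, setting out from 3 and returning at 6.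
- Diyne 3, in threefold excess, is treated with one equivalent each of LiN(SiMe3)2 and LiOOt-Bu and then with TIPSOTf to give triisopropyl(penta-1,4-diyn-1-yloxy)silane F3.
- The excess of volatile 3 is evaporated and F3 is purified.
- The same metalation, oxidation and silylation at the remaining terminal alkyne of F3 gives 6.

**Step 7.** Acid-induced ipso-protonation at C3' can cleave or scramble the methylene bridge before both rings are acylated and deactivated, and O-acylation competes with C-acylation. Fallback: the acyl groups are introduced by anionic chemistry, setting out from 20 and returning at 21.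
- All four phenols of 20 are protected (NaH, MOMCl, DMF) to give bis[4-methoxy-2,6-bis(methoxymethoxy)-3-methylphenyl]methane F4.
- Twofold directed ortho-lithiation at the C–H between the methoxy and a methoxymethoxy group (n-BuLi, TMEDA, THF, 0 °C) and quench with N-methoxy-N,3-dimethylbutanamide gives bis[4-methoxy-2,6-bis(methoxymethoxy)-3-methyl-5-(3-methylbutanoyl)phenyl]methane F5.
- HCl in methanol at 20 °C removes the acetals from the now deactivated rings and gives 21.

**Step 4.** Dimerisation and oligomerisation of the monoalkylketene 11 can outrun its cycloaddition with the volatile ynol ether 9. Fallback: a more electrophilic, less dimerisation-prone ketene is used and the extra substituent removed afterwards, setting out from 9 and returning at 12.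
- 2-Chloropropanoyl chloride and Et3N generate chloro(methyl)ketene F6 in the presence of 9.
- The [2+2] cycloaddition gives 4-chloro-3-methoxy-4-methylcyclobut-2-en-1-one F7.
- Reductive dechlorination of the α-chloro ketone (Zn dust, AcOH, MeOH, 0 °C) gives 12.

## Further compounds

F1 | step 5 | tert-butyl{3-methoxy-2-methyl-5-(triisopropylsilyloxy)-6-[3-(triisopropylsilyloxy)prop-2-yn-1-yl]phenoxy}dimethylsilane | COc1cc(O[Si](C(C)C)(C(C)C)C(C)C)c(CC#CO[Si](C(C)C)(C(C)C)C(C)C)c(O[Si](C)(C)C(C)(C)C)c1C
F2 | step 5 | 2-{[2-(tert-butyldimethylsilyloxy)-4-methoxy-3-methyl-6-(triisopropylsilyloxy)phenyl]methyl}-5-methoxy-6-methyl-3-(triisopropylsilyloxy)phenol | COc1cc(O[Si](C(C)C)(C(C)C)C(C)C)c(Cc2c(O)c(C)c(OC)cc2O[Si](C(C)C)(C(C)C)C(C)C)c(O[Si](C)(C)C(C)(C)C)c1C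
F3 | step 2 | triisopropyl(penta-1,4-diyn-1-yloxy)silane | C#CCC#CO[Si](C(C)C)(C(C)C)C(C)C
F4 | step 7 | bis[4-methoxy-2,6-bis(methoxymethoxy)-3-methylphenyl]methane | COCOc1cc(OC)c(C)c(OCOC)c1Cc1c(OCOC)cc(OC)c(C)c1OCOC
F5 | step 7 | bis[4-methoxy-2,6-bis(methoxymethoxy)-3-methyl-5-(3-methylbutanoyl)phenyl]methane | COCOc1c(C(=O)CC(C)C)c(OC)c(C)c(OCOC)c1Cc1c(OCOC)c(C(=O)CC(C)C)c(OC)c(C)c1OCOC
F6 | step 4 | chloro(methyl)ketene (2-chloroprop-1-en-1-one) | CC(Cl)=C=O
F7 | step 4 | racemic 4-chloro-3-methoxy-4-methylcyclobut-2-en-1-one | COC1=CC(=O)C1(C)Cl
A1 | alternative 1 | doubly di-tert-butylsilylene-bridged target (C2'/C2''' and C4'/C4''' oxygens each joined through Si(t-Bu)2) | Cc1c(OC)c(C(=O)CC(C)C)c2c3c1O[Si](C(C)(C)C)(C(C)(C)C)Oc1c(C)c(OC)c(C(=O)CC(C)C)c(c1C3)O[Si](C(C)(C)C)(C(C)(C)C)O2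
A2 | alternative 1 | doubly di-tert-butylsilylene-bridged hexaphenol with free hydroxyls at C6' and C6''' | Cc1c(O)c(C(=O)CC(C)C)c2c3c1O[Si](C(C)(C)C)(C(C)(C)C)Oc1c(C)c(O)c(C(=O)CC(C)C)c(c1C3)O[Si](C(C)(C)C)(C(C)(C)C)O2
A3 | alternative 1 | bis[2,4,6-trihydroxy-3-methyl-5-(3-methylbutanoyl)phenyl]methane | CC(C)CC(=O)c1c(O)c(C)c(O)c(Cc2c(O)c(C)c(O)c(C(=O)CC(C)C)c2O)c1O
A4 | alternative 2 | bis[4-hydroxy-2,6-bis(methoxymethoxy)-3-methyl-5-(3-methylbutanoyl)phenyl]methane | COCOc1c(C)c(O)c(C(=O)CC(C)C)c(OCOC)c1Cc1c(OCOC)c(C)c(O)c(C(=O)CC(C)C)c1OCOC
A5 | alternative 2 | bis[2,6-bis(methoxymethoxy)-3-methyl-4-(trifluoromethanesulfonyloxy)-5-(trimethylsilyl)phenyl]methane | COCOc1c(C)c(OS(=O)(=O)C(F)(F)F)c([Si](C)(C)C)c(OCOC)c1Cc1c(OCOC)c(C)c(OS(=O)(=O)C(F)(F)F)c([Si](C)(C)C)c1OCOC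
A6 | alternative 3 | bis[6-hydroxy-4-methoxy-3-methyl-5-(3-methylbutanoyl)-2-(pivaloyloxy)phenyl]methane | COc1c(C)c(OC(=O)C(C)(C)C)c(Cc2c(O)c(C(=O)CC(C)C)c(OC)c(C)c2OC(=O)C(C)(C)C)c(O)c1C(=O)CC(C)C
A7 | alternative 3 | bis[4-methoxy-3-methyl-5-(3-methylbutanoyl)-2-(pivaloyloxy)phenyl]methane | COc1c(C)c(OC(=O)C(C)(C)C)c(Cc2cc(C(=O)CC(C)C)c(OC)c(C)c2OC(=O)C(C)(C)C)cc1C(=O)CC(C)C
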